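A one-step world has E meet D and give Z; these flasks have a stop on the way, X, made from E on J and passed on with D on Q, while L holds part of J as J.L.

| setting | theta | beta | epsilon | zeta |
|---|---|---|---|---|
| E | 0.075 M | 0.075 M | 0.075 M (fed, over 15 min) | 0.075 M |
| D | 0.0712 M | 0.0712 M (in portions, 2, over 15 min) | 0.0712 M | 0.0712 M (fed, over 15 min) |
| J | 75 µM | 75 µM | 75 µM | 75 µM |
| Q | 0.75 mM | 0.75 mM | 0.75 mM | 0.75 mM |
| L | 0.23 mM | 0.23 mM | 0.23 mM | 0.23 mM |
| time | 25 min | 25 min | 25 min | 25 min |
| remark | everything together at the start | first portion at the start, last at 15 min | all else is in the flask from the start; the feed brings no volume worth counting | all else is in the flask from the start; the feed brings no volume worth counting |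

    E + J ⇌ J + X (K1 = 0.772, k1 = 12700 M⁻¹ min⁻¹)
    D + Q + X → Q + Z (k2 = 24100 M⁻² min⁻¹)
    J + L ⇌ J.L, settled at all times (K3 = 10000 M⁻¹)

1. the best flask by amount of Z, in percent of the E charged; "all alike" if 1.5 percentage points covers them all (theta / beta / epsilon / zeta / all alike)
2. amount of Z at the end, in percent of the E charged, theta
3. amount of Z at the end, in percent of the E charged, beta
4. amount of Z at the end, in percent of the E charged, epsilon
5. amount of Z at the end, in percent of the E charged, zeta

I first set theta beside a neighbour, the same flask with Q at 4.5 × 10⁻⁴ M in place of 0.75 mM. The scheme returns Q unchanged, so I expected both to head for one ceiling, with D the limiting reagent at 94.9% of the E charged, and to differ in pace.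

Taking L as charged, I found that free J exchanges E and X, both ways together, at 0.663 min⁻¹. X goes on at 1.29 min⁻¹ with D as charged. With D at a quarter of its charge that drain is 0.322 min⁻¹, less than the exchange, so late on I treated E and X as one balanced pool. Its share standing as X is

f = 0.436

D and the pool start at 0.0712 M and 0.075 M, so I let them fall together at second order. I call the reciprocal of the second step's constant times Q, f and D as charged the tail time:

τ = 1.78 min

D left, as a share of its charge, after time t = τ/(τ + t)

I neglected the excess of E and the early stretch before the balance.

Theta: Z = 88.6%

Neighbour: τ = 2.97 min, so Z = 84.8%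

In beta I took the first portion as used by 15 min, since its pseudo-first-order lifetime against the excess pool is 3.22 min, shorter than that. The last portion then runs on a tail time of 3.57 min.

Beta: Z = 82.5%

For epsilon and zeta I let the fed material arrive at the middle of the feed, which leaves 17.5 min in each, so my reckoning gave the two flasks one number.

Epsilon: Z = 86.2%

Zeta: Z = 86.2%

Best: theta

The forecast named theta, with 88.5% for theta, 82% for beta, 83.5% for epsilon and 84% for zeta, holding that “having everything in from the start gives the longest effective reaction time”, and its epsilon stood lower than mine.

The run gave Z at 89.1% in theta, 82.5% in beta, 83.7% in epsilon and 85.3% in zeta, with theta best. At 25.0 min theta held D at 6.13% of its charge against my 6.66%, and in theta the relaxation half-life of E and X by the first step alone, both ways together, 0.893 min, was far shorter than the tail time grown by then to 26.8 min. The neighbour, on its tail time of 2.97 min, ended with Z at 85.0% and D at 10.5% of its charge.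

The numbers stand for no real mixture, and the outcome is calculated.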